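**Strategy.** The plan cuts the C5=C6 enol-lactone alkene (germacranolide numbering), the only double bond inside the nine-membered oxonane ring (O, C1, C10, C9, C8, C7, C6, C5, C4), after inserting a sulfonyl group between C5 and C6. A Ramberg–Bäcklund reaction of that ten-membered cyclic sulfone extrudes SO2, contracts the ring by one atom and sets the ring-cis (E) γ-ylidene butenolide in one operation, both C6 epimers converging. The precursor is a bridged methyl ketal (C1–O–C4) whose C5 is tied through SO2 to the acetal carbon C6 of a γ-sulfonyl butenolide. It comes from a silylfuran-derived alkyne (C8, C10 set), (S)-2-methylglycidol (C4) and thioacetic acid.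

Key step: step 16

Remark: C1 = hemiketal carbon, C2/C3 = CH2CH2, C4 = methyl-bearing ether carbon, C7=C11 = butenolide alkene, C8 = acyloxy carbon, C10 = CHMe, C12 = lactone C=O, C13 = CH2OAc; FurSi = 5-(tert-butyldimethylsilyl)-4-{[(tert-butyldiphenylsilyl)oxy]methyl}furan-3-yl; (S)-2-methylglycidol is assumed to be purchasable.

**Step 1**
Reactants: 1 furan-3-ylmethanol
Product: 3 [2-(tert-butyldimethylsilyl)furan-3-yl]methanol, via silyl ether 2 (not isolated)
Conditions: n-BuLi (1.05 equiv), THF, −78 °C; TBSCl; then n-BuLi (1.2 equiv), HMPA, −78 °C → rt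
Reagents that add atoms: tert-butyldimethylsilyl chloride, CC(C)(C)[Si](C)(C)Cl
Why: O-silylation followed by C2-lithiation and 1,4 O→C silyl migration (retro-Brook rearrangement) should place silicon on the furan α-carbon next to the hydroxymethyl group, the future C12.

**Step 2**
Reactants: 3 [2-(tert-butyldimethylsilyl)furan-3-yl]methanol
Product: 4 5-(tert-butyldimethylsilyl)-4-(hydroxymethyl)furan-3-carbaldehyde
Conditions: n-BuLi (2.3 equiv), DME, 0 °C; DMF; aq. NH4Cl
Reagents that add atoms: N,N-dimethylformamide, CN(C)C=O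
Why: With C2 blocked by silicon, the lithium alkoxide should direct ortho-lithiation to C4, and formylation there installs C8.

**Step 3**
Reactants: 4 5-(tert-butyldimethylsilyl)-4-(hydroxymethyl)furan-3-carbaldehyde
Product: 5 FurSi-carbaldehyde
Conditions: TBDPSCl, imidazole, DMF, rt
Reagents that add atoms: tert-butyl(chloro)diphenylsilane, CC(C)(C)[Si](Cl)(c1ccccc1)c1ccccc1
Why: Standard silylation of the primary alcohol (C13–O) gives an acid- and base-robust ether.

**Step 4**
Reactants: 5 FurSi-carbaldehyde; 6 methyl acrylate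
Product: 7 methyl 4-oxo-4-(FurSi)butanoate
Conditions: 3-benzyl-5-(2-hydroxyethyl)-4-methylthiazolium chloride (20 mol %), Et3N, 1,4-dioxane, 80 °C
Reagents that add atoms: none
Why: Stetter reaction: the thiazolium-derived acyl anion equivalent of the heteroaryl aldehyde adds 1,4 to the acrylate, delivering C9, C10 and C1.

**Step 5**
Reactants: 7 methyl 4-oxo-4-(FurSi)butanoate
Product: 9 (5S)-5-(FurSi)oxolan-2-one, via hydroxy ester 8 (not isolated)
Conditions: RuCl[(S,S)-TsDPEN](p-cymene) (1 mol %), HCO2H/Et3N (5:2), DMF, 40 °C; then PPTS (cat.), toluene, 60 °C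
Reagents that add atoms: none
Why: Noyori asymmetric transfer hydrogenation of the heteroaryl ketone, where the (S,S)-catalyst should give the S carbinol (C8) as for aryl alkyl ketones, followed by lactonisation of the γ-hydroxy ester.

**Step 6**
Reactants: 9 (5S)-5-(FurSi)oxolan-2-one
Product: 10 (3R,5S)-3-methyl-5-(FurSi)oxolan-2-one
Conditions: LDA, THF, −78 °C; MeI, −78 → −40 °C
Reagents that add atoms: iodomethane, CI
Why: Lactone enolate alkylation, with MeI approaching anti to the C5 substituent, should give the trans lactone and so set C10 as R relative to C8.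

**Step 7**
Reactants: 10 (3R,5S)-3-methyl-5-(FurSi)oxolan-2-one
Product: 12 (1S,3R)-3-methyl-1-(FurSi)pent-4-yn-1-ol, via lactol 11 (not isolated)
Conditions: DIBAL-H, CH2Cl2, −78 °C; MeOH; then dimethyl (1-diazo-2-oxopropyl)phosphonate, K2CO3, MeOH, 0 °C → rt
Reagents that add atoms: dimethyl (1-diazo-2-oxopropyl)phosphonate, CC(=O)C(=[N+]=[N-])P(=O)(OC)OC
Why: Partial reduction to the lactol and Ohira–Bestmann homologation of its open aldehyde form should give the terminal alkyne (C1≡C2) under conditions mild enough to keep the α-methyl centre.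

**Step 8**
Reactants: 12 (1S,3R)-3-methyl-1-(FurSi)pent-4-yn-1-ol
Product: 13 triisopropylsilyl ether of 12
Conditions: TIPSOTf, 2,6-lutidine, CH2Cl2, 0 °C
Reagents that add atoms: triisopropylsilyl trifluoromethanesulfonate, CC(C)[Si](C(C)C)(C(C)C)OS(=O)(=O)C(F)(F)F
Why: Silylation masks the C8 hydroxyl, which would otherwise compete for the alkyne (5-exo) in step 15.

**Step 9**
Reactants: 14 (S)-2-methylglycidol
Product: 15 (R)-(2-methyloxiran-2-yl)methyl 4-methylbenzenesulfonate
Conditions: TsCl, Et3N, DMAP (cat.), CH2Cl2, 0 °C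
Reagents that add atoms: 4-methylbenzenesulfonyl chloride, Cc1ccc(cc1)S(=O)(=O)Cl
Why: Sulfonylation of the primary alcohol leaves the quaternary centre (future C4) untouched; the descriptor changes only through CIP priorities.

**Step 10**
Reactants: 13 triisopropylsilyl ether of 12; 15 (R)-(2-methyloxiran-2-yl)methyl 4-methylbenzenesulfonate
Product: 16 (2R,6R,8S)-2-hydroxy-2,6-dimethyl-8-(FurSi)-8-(triisopropylsilyloxy)oct-4-yn-1-yl tosylate
Conditions: 13, n-BuLi, THF, −78 °C; BF3·OEt2; then 15, −78 °C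
Reagents that add atoms: none
Why: BF3-promoted alkynylation of the epoxide (Yamaguchi–Hirao conditions) at its CH2 terminus forms C2–C3 and frees the tertiary C4 alcohol without touching the stereocentre.

**Step 11**
Reactants: 16 hydroxy tosylate
Product: 18 S-[(2R,6R,8S)-2-hydroxy-2,6-dimethyl-8-(FurSi)-8-(triisopropylsilyloxy)oct-4-yn-1-yl] ethanethioate, via epoxide 17 (not isolated)
Conditions: DBU, DMF, rt; then AcSH, 40 °C
Reagents that add atoms: thioacetic acid, CC(=O)S
Why: Intramolecular Williamson closure to the 2,2-disubstituted epoxide and thioacetate opening at its CH2 carbon should bring sulfur onto the otherwise neopentyl-like C5 with C4 unchanged.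

**Step 12**
Reactants: 18 hydroxy thioacetate
Product: 19 γ-hydroxybutenolide thioacetate (C12 lactone C=O; C6 lactol carbon; lactol epimers)
Conditions: O2, hν (visible), rose bengal (cat.), CH2Cl2, −78 °C; then aqueous work-up
Reagents that add atoms: dioxygen, O=O
Why: Singlet-oxygen [4+2] photooxygenation of the 2-silylfuran, with silyl migration to the peroxide oxygen, should put the carbonyl on the silicon-bearing carbon (C12) and the lactol on C6 regiospecifically.

**Step 13**
Reactants: 19 γ-hydroxybutenolide thioacetate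
Product: 21 eleven-membered cyclic S,O-acetal (C6–S–C5 link; C1≡C2 alkyne; 4-OH; 8-OTIPS; 13-OTBDPS; 4R,8S,10R; C6 epimers), via thiol pseudo-ester 20 (not isolated)
Conditions: HCl (1.25 M in MeOH), 40 °C; evaporate; then CSA (cat.), CH2Cl2 (1 mM), 5 Å MS, 40 °C
Reagents that add atoms: none
Why: Acid methanolysis frees the thiol and makes the methyl pseudo-ester; dilute acid catalysis with methanol scavenging should then drive intramolecular thioacetalisation at C6, the S,O-acetal being the thermodynamic sink.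

**Step 14**
Reactants: 21 cyclic S,O-acetal
Product: 22 eleven-membered cyclic sulfone (as 21 with SO2 between C5 and C6)
Conditions: mCPBA (2.5 equiv), NaHCO3, CH2Cl2, 0 °C → rt
Reagents that add atoms: 3-chloroperbenzoic acid, OOC(=O)c1cccc(Cl)c1
Why: Sulfide-to-sulfone oxidation; the alkyne and the electron-poor butenolide alkene should not react with the peracid.

**Step 15**
Reactants: 22 cyclic sulfone
Product: 24 bridged methyl ketal sulfone (1-OMe; C1–O–C4 oxolane; ten-membered ring S, C5, C4, O, C1, C10, C9, C8, C7, C6; 1S,4R,8S,10R), via cyclic enol ether 23 (not isolated)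
Conditions: Ph3PAuNTf2 (5 mol %), PPTS (10 mol %), MeOH/CH2Cl2, rt
Reagents that add atoms: methanol, CO
Why: Gold(I)-catalysed 5-endo-dig cycloisomerisation of the homopropargylic C4 alcohol onto C1 and hydroalkoxylation of the enol ether should give the ketal; the bridge forces C10 and C5 cis on the oxolane, which fixes C1 as S.

**Step 16**
Reactants: 24 bridged methyl ketal sulfone
Product: 27 ring-contracted (E)-γ-ylidene butenolide (C5=C6; 1-OMe; 8-OTIPS; 13-OTBDPS; 1S,4R,8S,10R), via chloro sulfone 25 (not isolated), via episulfone 26 (not isolated)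
Conditions: LiHMDS, THF, −78 °C; C2Cl6; then KOt-Bu, THF, −78 → 0 °C
Reagents that add atoms: none
Why: LiHMDS removes the C6–H (activated by the sulfone and the vinylogous lactone carbonyl) and hexachloroethane chlorinates C6 to 25; KOt-Bu then deprotonates the α′-CH2 (C5), whose carbanion displaces chloride at C6 to give episulfone 26, which loses SO2 to form the C5=C6 alkene (Ramberg–Bäcklund reaction). The closest precedents are Ramberg–Bäcklund contractions of macrocyclic α-halo sulfones to medium-ring alkenes and the conversion of α-alkoxy (anomeric) sulfones into exocyclic enol ethers. The only ring closed is the transient three-membered episulfone (3-exo-tet); the nine-membered oxonane arises from the ten-membered thia-oxa ring by loss of the sulfur atom. No stereocentre is created: the alkene geometry (C4 cis to C7, i.e. E) is dictated by the nine-membered ring and its oxolane bridge, which cannot hold a trans alkene, and both C6 epimers of 24 converge. The step needs chlorination at C6 rather than C11 of the ambident anion (C11 is fully substituted and C6 attack keeps conjugation) and C5 deprotonation without lactone attack (hindered base, −78 °C, intramolecular displacement).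

**Step 17**
Reactants: 27 ring-contracted ylidene butenolide
Product: 28 8,13-diol (1-OMe ketal retained)
Conditions: TBAF, AcOH, THF, 40 °C
Reagents that add atoms: none
Why: Buffered fluoride desilylation should remove both silyl ethers without opening the base-sensitive enol lactone or the ketal.

**Step 18**
Reactants: 28 8,13-diol
Product: 29 13-O-acetate with free 8-OH
Conditions: AcCl (1.05 equiv), 2,4,6-collidine, CH2Cl2, −78 °C
Reagents that add atoms: acetyl chloride, CC(=O)Cl
Why: Kinetically selective acylation of the primary allylic alcohol over the hindered secondary C8 alcohol.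

**Step 19**
Reactants: 30 ethyl 2-(triphenylphosphoranylidene)propanoate; 31 (tert-butyldimethylsilyloxy)acetaldehyde
Product: 32 ethyl (E)-4-(tert-butyldimethylsilyloxy)-2-methylbut-2-enoate
Conditions: CH2Cl2, rt
Reagents that add atoms: none
Why: Wittig olefination with a stabilised α-methyl ylide should give the (E)-trisubstituted enoate.

**Step 20**
Reactants: 32 ethyl (E)-4-(tert-butyldimethylsilyloxy)-2-methylbut-2-enoate
Product: 33 (E)-4-(tert-butyldimethylsilyloxy)-2-methylbut-2-enoic acid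
Conditions: LiOH, THF/H2O, 0 °C → rt; dilute HCl to pH 4
Reagents that add atoms: lithium hydroxide (aqueous), [Li+].[OH-]
Why: Saponification of the ethyl ester under conditions that a primary TBS ether should survive.

**Step 21**
Reactants: 33 (E)-4-(tert-butyldimethylsilyloxy)-2-methylbut-2-enoic acid; 29 13-O-acetate with free 8-OH
Product: 35 8-O-[(E)-4-(tert-butyldimethylsilyloxy)-2-methylbut-2-enoyl] 13-O-acetyl 1-O-methyl ketal, via mixed anhydride 34 (not isolated)
Conditions: 2,4,6-trichlorobenzoyl chloride, Et3N, THF, 0 °C; then 29, DMAP, toluene, rt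
Reagents that add atoms: none
Why: Yamaguchi esterification acylates the hindered secondary C8 alcohol under mild conditions with retention at C8.

**Step 22**
Reactants: 35 protected ester
Product: 36 CNP0154520.1
Conditions: HF (48 % aq.), MeCN/H2O, 0 °C → rt
Reagents that add atoms: water, O
Why: Aqueous acid should cleave the primary silyl ether and exchange the methyl ketal for the hemiketal through the C1 oxocarbenium ion; the 1S hydroxyl is the only arrangement the bridged bicycle allows, and C10 is not enolised under these conditions.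

**Compound list**

1 | furan-3-ylmethanol | OCc1ccoc1 | starting material
2 | tert-butyl(furan-3-ylmethoxy)dimethylsilane | CC(C)(C)[Si](C)(C)OCc1ccoc1 | intermediate
3 | [2-(tert-butyldimethylsilyl)furan-3-yl]methanol | OCc1ccoc1[Si](C)(C)C(C)(C)C | intermediate
4 | 5-(tert-butyldimethylsilyl)-4-(hydroxymethyl)furan-3-carbaldehyde | O=Cc1coc([Si](C)(C)C(C)(C)C)c1CO | intermediate
5 | 5-(tert-butyldimethylsilyl)-4-{[(tert-butyldiphenylsilyl)oxy]methyl}furan-3-carbaldehyde (FurSi-carbaldehyde) | O=Cc1coc([Si](C)(C)C(C)(C)C)c1CO[Si](c1ccccc1)(c1ccccc1)C(C)(C)C | intermediate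
6 | methyl acrylate | C=CC(=O)OC | starting material
7 | methyl 4-oxo-4-(FurSi)butanoate | COC(=O)CCC(=O)c1coc([Si](C)(C)C(C)(C)C)c1CO[Si](c1ccccc1)(c1ccccc1)C(C)(C)C | intermediate
8 | methyl (4S)-4-hydroxy-4-(FurSi)butanoate | COC(=O)CC[C@H](O)c1coc([Si](C)(C)C(C)(C)C)c1CO[Si](c1ccccc1)(c1ccccc1)C(C)(C)C | intermediate
9 | (5S)-5-(FurSi)oxolan-2-one | O=C1CC[C@@H](c2coc([Si](C)(C)C(C)(C)C)c2CO[Si](c2ccccc2)(c2ccccc2)C(C)(C)C)O1 | intermediate
10 | (3R,5S)-3-methyl-5-(FurSi)oxolan-2-one | O=C1[C@H](C)C[C@@H](c2coc([Si](C)(C)C(C)(C)C)c2CO[Si](c2ccccc2)(c2ccccc2)C(C)(C)C)O1 | intermediate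
11 | (3R,5S)-3-methyl-5-(FurSi)oxolan-2-ol (anomers) | OC1[C@H](C)C[C@@H](c2coc([Si](C)(C)C(C)(C)C)c2CO[Si](c2ccccc2)(c2ccccc2)C(C)(C)C)O1 | intermediate
12 | (1S,3R)-3-methyl-1-(FurSi)pent-4-yn-1-ol | C#C[C@H](C)C[C@@H](c1coc([Si](C)(C)C(C)(C)C)c1CO[Si](c1ccccc1)(c1ccccc1)C(C)(C)C)O | intermediate
13 | {[(1S,3R)-3-methyl-1-(FurSi)pent-4-yn-1-yl]oxy}tri(propan-2-yl)silane | C#C[C@H](C)C[C@@H](c1coc([Si](C)(C)C(C)(C)C)c1CO[Si](c1ccccc1)(c1ccccc1)C(C)(C)C)O[Si](C(C)C)(C(C)C)C(C)C | intermediate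
14 | (S)-2-methylglycidol, (2S)-(2-methyloxiran-2-yl)methanol | OC[C@@]1(C)CO1 | starting material
15 | (R)-(2-methyloxiran-2-yl)methyl 4-methylbenzenesulfonate | Cc1ccc(cc1)S(=O)(=O)OC[C@@]1(C)CO1 | intermediate
16 | (2R,6R,8S)-2-hydroxy-2,6-dimethyl-8-(FurSi)-8-(triisopropylsilyloxy)oct-4-yn-1-yl 4-methylbenzenesulfonate | Cc1ccc(cc1)S(=O)(=O)OC[C@@](O)(C)CC#C[C@H](C)C[C@@H](c1coc([Si](C)(C)C(C)(C)C)c1CO[Si](c1ccccc1)(c1ccccc1)C(C)(C)C)O[Si](C(C)C)(C(C)C)C(C)C | intermediate
17 | (2R)-2-methyl-2-[(4R,6S)-4-methyl-6-(FurSi)-6-(triisopropylsilyloxy)hex-2-yn-1-yl]oxirane | C[C@@]1(CC#C[C@H](C)C[C@@H](c2coc([Si](C)(C)C(C)(C)C)c2CO[Si](c2ccccc2)(c2ccccc2)C(C)(C)C)O[Si](C(C)C)(C(C)C)C(C)C)CO1 | intermediate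
18 | S-[(2R,6R,8S)-2-hydroxy-2,6-dimethyl-8-(FurSi)-8-(triisopropylsilyloxy)oct-4-yn-1-yl] ethanethioate | CC(=O)SC[C@@](O)(C)CC#C[C@H](C)C[C@@H](c1coc([Si](C)(C)C(C)(C)C)c1CO[Si](c1ccccc1)(c1ccccc1)C(C)(C)C)O[Si](C(C)C)(C(C)C)C(C)C | intermediate
19 | S-{(2R,6R,8S)-2-hydroxy-8-[2-hydroxy-5-oxo-4-(tert-butyldiphenylsilyloxymethyl)-2,5-dihydrofuran-3-yl]-2,6-dimethyl-8-(triisopropylsilyloxy)oct-4-yn-1-yl} ethanethioate (lactol epimers) | CC(=O)SC[C@@](O)(C)CC#C[C@H](C)C[C@@H](C1=C(CO[Si](c2ccccc2)(c2ccccc2)C(C)(C)C)C(=O)OC1O)O[Si](C(C)C)(C(C)C)C(C)C | intermediate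
20 | thiol corresponding to 19 with the lactol as its methyl pseudo-ester (C6–OMe) | SC[C@@](O)(C)CC#C[C@H](C)C[C@@H](C1=C(CO[Si](c2ccccc2)(c2ccccc2)C(C)(C)C)C(=O)OC1OC)O[Si](C(C)C)(C(C)C)C(C)C | intermediate
21 | eleven-membered cyclic S,O-acetal: 6,12-butenolide with C6–S–C5 link, C1≡C2 alkyne, 4-OH, 8-OTIPS, 13-OTBDPS, (4R,8S,10R), C6 epimers | O=C1OC2SC[C@@](O)(C)CC#C[C@H](C)C[C@H](O[Si](C(C)C)(C(C)C)C(C)C)C2=C1CO[Si](c1ccccc1)(c1ccccc1)C(C)(C)C | intermediate
22 | cyclic sulfone of 21 | O=C1OC2S(=O)(=O)C[C@@](O)(C)CC#C[C@H](C)C[C@H](O[Si](C(C)C)(C(C)C)C(C)C)C2=C1CO[Si](c1ccccc1)(c1ccccc1)C(C)(C)C | intermediate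
23 | bridged cyclic enol ether sulfone (C1=C2 in a 2,3-dihydrofuran, C1–O–C4) | O=C1OC2S(=O)(=O)C[C@@]3(C)CC=C(O3)[C@H](C)C[C@H](O[Si](C(C)C)(C(C)C)C(C)C)C2=C1CO[Si](c1ccccc1)(c1ccccc1)C(C)(C)C | intermediate
24 | bridged methyl ketal sulfone, (1S,4R,8S,10R), 1-OMe, C5–SO2–C6, 8-OTIPS, 13-OTBDPS | O=C1OC2S(=O)(=O)C[C@@]3(C)CC[C@](OC)(O3)[C@H](C)C[C@H](O[Si](C(C)C)(C(C)C)C(C)C)C2=C1CO[Si](c1ccccc1)(c1ccccc1)C(C)(C)C | intermediate
25 | 6-chloro derivative of sulfone 24 | O=C1OC2(Cl)S(=O)(=O)C[C@@]3(C)CC[C@](OC)(O3)[C@H](C)C[C@H](O[Si](C(C)C)(C(C)C)C(C)C)C2=C1CO[Si](c1ccccc1)(c1ccccc1)C(C)(C)C | intermediate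
26 | episulfone (thiirane 1,1-dioxide spanning C5 and C6) | O=C1OC24S(=O)(=O)C4[C@@]3(C)CC[C@](OC)(O3)[C@H](C)C[C@H](O[Si](C(C)C)(C(C)C)C(C)C)C2=C1CO[Si](c1ccccc1)(c1ccccc1)C(C)(C)C | intermediate
27 | (1S,4R,8S,10R)-1-O-methyl-8-O-TIPS-13-O-TBDPS hirsutinolide core with (E)-C5=C6 γ-ylidene butenolide | CC(C)(C)[Si](c1ccccc1)(c1ccccc1)OCC1=C2/C(=C\[C@@]3(C)CC[C@](OC)(O3)[C@H](C)C[C@@H]2O[Si](C(C)C)(C(C)C)C(C)C)OC1=O | intermediate
28 | 8,13-diol of 27 (1-OMe retained) | OCC1=C2/C(=C\[C@@]3(C)CC[C@](OC)(O3)[C@H](C)C[C@@H]2O)OC1=O | intermediate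
29 | 13-O-acetate of 28 with free 8-OH | CC(=O)OCC1=C2/C(=C\[C@@]3(C)CC[C@](OC)(O3)[C@H](C)C[C@@H]2O)OC1=O | intermediate
30 | ethyl 2-(triphenylphosphoranylidene)propanoate | CCOC(=O)C(C)=P(c1ccccc1)(c1ccccc1)c1ccccc1 | starting material
31 | (tert-butyldimethylsilyloxy)acetaldehyde | O=CCO[Si](C)(C)C(C)(C)C | starting material
32 | ethyl (E)-4-(tert-butyldimethylsilyloxy)-2-methylbut-2-enoate | CCOC(=O)/C(C)=C/CO[Si](C)(C)C(C)(C)C | intermediate
33 | (E)-4-(tert-butyldimethylsilyloxy)-2-methylbut-2-enoic acid | OC(=O)/C(C)=C/CO[Si](C)(C)C(C)(C)C | intermediate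
34 | mixed anhydride of 33 with 2,4,6-trichlorobenzoic acid | O=C(OC(=O)/C(C)=C/CO[Si](C)(C)C(C)(C)C)c1c(Cl)cc(Cl)cc1Cl | intermediate
35 | 8-O-[(E)-4-(tert-butyldimethylsilyloxy)-2-methylbut-2-enoyl] 13-O-acetyl 1-O-methyl ketal, (1S,4R,8S,10R) | CC(=O)OCC1=C2/C(=C\[C@@]3(C)CC[C@](OC)(O3)[C@H](C)C[C@@H]2OC(=O)/C(C)=C/CO[Si](C)(C)C(C)(C)C)OC1=O | intermediate
36 | CNP0154520.1, (1S,4R,8S,10R)-13-acetoxy-1-hydroxy-8-[(E)-4-hydroxy-2-methylbut-2-enoyloxy]-1,4-epoxygermacra-5(E),7(11)-dien-12,6-olide | CC(=O)OCC1=C2/C(=C\[C@@]3(C)CC[C@](O)(O3)[C@H](C)C[C@@H]2OC(=O)/C(C)=C/CO)OC1=O | target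

**Total steps:** 22. **Longest linear sequence:** 19 (steps 1–8, 10–18, 21, 22).

**Steps most likely to fail**

1. Step 16. Chlorine transfer to the ambident sulfonyl dienolate may be slow or go to C11, and the C5 carbanion may expel the C4 ether oxygen (opening the oxolane) faster than it closes the episulfone. Fallback (sets out from 21, comes back at 25): the chlorine is placed at the sulfide oxidation level, where no carbanion is needed. Sulfide 21 is treated with NCS (CH2Cl2/CCl4, 0 °C); a Pummerer-type chlorosulfonium–thionium sequence should put chlorine on the more acidic C6 to give the 6-chloro sulfide F1, which is oxidised in the same flask with mCPBA to the 6-chloro sulfone F2. Gold-catalysed transannular ketalisation of F2 in methanol (conditions of step 15) should then give 25, which is exposed to KOt-Bu at −78 °C as in the second stage of step 16, so that the C5 carbanion forms only in the presence of its internal electrophile.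

2. Step 13. Closing an eleven-membered ring around a linear alkyne under reversible conditions may favour oligomers over the monomeric S,O-acetal. Fallback (sets out from 16, comes back at 24): the oxolane is built first so that the ring closure is ten-membered onto a preorganised 2,5-disubstituted oxolane. Gold-catalysed ketalisation of 16 in methanol gives the ketal tosylate F3; KSAc (DMF, 80 °C) displaces the tosylate to give the ketal thioacetate F4; photooxygenation as in step 12 gives the ketal hydroxybutenolide F5. HCl/MeOH then frees the ketal thiol pseudo-ester F6, which is cyclised with BF3·OEt2 (CH2Cl2, −40 °C, high dilution, MeOH/Et3N quench to restore the C1 ketal) to the bridged cyclic S,O-acetal F7; mCPBA oxidation gives 24.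

3. Step 15. Intermolecular methanol addition to the cycloalkyne or isomerisation of the enol ether toward C10 (epimerisation) may compete with transannular oxyauration. Fallback (sets out from 22, comes back at 24): halonium-induced cyclisation replaces π-acid catalysis. NIS (MeCN, 0 °C) effects 5-endo-dig iodoetherification of 22 to the iodo enol ether F8; CSA in methanol adds methanol across the enol ether to give the iodo ketal F9; Bu3SnH/AIBN (toluene, 80 °C) removes iodine to give 24.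

**Further compounds**

F1 | step 16 | 6-chloro derivative of cyclic S,O-acetal 21 | O=C1OC2(Cl)SC[C@@](O)(C)CC#C[C@H](C)C[C@H](O[Si](C(C)C)(C(C)C)C(C)C)C2=C1CO[Si](c1ccccc1)(c1ccccc1)C(C)(C)C
F2 | step 16 | 6-chloro derivative of cyclic sulfone 22 | O=C1OC2(Cl)S(=O)(=O)C[C@@](O)(C)CC#C[C@H](C)C[C@H](O[Si](C(C)C)(C(C)C)C(C)C)C2=C1CO[Si](c1ccccc1)(c1ccccc1)C(C)(C)C
F3 | step 13 | ketal tosylate: {(2R)-5-methoxy-2-methyl-5-[(2R,4S)-4-(FurSi)-4-(triisopropylsilyloxy)butan-2-yl]oxolan-2-yl}methyl tosylate (C1 anomers) | Cc1ccc(cc1)S(=O)(=O)OC[C@@]1(C)CCC(OC)(O1)[C@H](C)C[C@@H](c1coc([Si](C)(C)C(C)(C)C)c1CO[Si](c1ccccc1)(c1ccccc1)C(C)(C)C)O[Si](C(C)C)(C(C)C)C(C)C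
F4 | step 13 | ketal thioacetate (tosylate of F3 replaced by SAc) | CC(=O)SC[C@@]1(C)CCC(OC)(O1)[C@H](C)C[C@@H](c1coc([Si](C)(C)C(C)(C)C)c1CO[Si](c1ccccc1)(c1ccccc1)C(C)(C)C)O[Si](C(C)C)(C(C)C)C(C)C
F5 | step 13 | ketal hydroxybutenolide thioacetate (furan of F4 oxidised as in 19) | CC(=O)SC[C@@]1(C)CCC(OC)(O1)[C@H](C)C[C@@H](C1=C(CO[Si](c2ccccc2)(c2ccccc2)C(C)(C)C)C(=O)OC1O)O[Si](C(C)C)(C(C)C)C(C)C
F6 | step 13 | ketal thiol methyl pseudo-ester | SC[C@@]1(C)CCC(OC)(O1)[C@H](C)C[C@@H](C1=C(CO[Si](c2ccccc2)(c2ccccc2)C(C)(C)C)C(=O)OC1OC)O[Si](C(C)C)(C(C)C)C(C)C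
F7 | step 13 | bridged cyclic S,O-acetal (sulfide corresponding to 24) | O=C1OC2SC[C@@]3(C)CC[C@](OC)(O3)[C@H](C)C[C@H](O[Si](C(C)C)(C(C)C)C(C)C)C2=C1CO[Si](c1ccccc1)(c1ccccc1)C(C)(C)C
F8 | step 15 | 2-iodo cyclic enol ether sulfone (iodo analogue of 23) | O=C1OC2S(=O)(=O)C[C@@]3(C)CC(I)=C(O3)[C@H](C)C[C@H](O[Si](C(C)C)(C(C)C)C(C)C)C2=C1CO[Si](c1ccccc1)(c1ccccc1)C(C)(C)C
F9 | step 15 | 2-iodo methyl ketal sulfone (2-iodo analogue of 24, C2 epimers) | O=C1OC2S(=O)(=O)C[C@@]3(C)CC(I)[C@](OC)(O3)[C@H](C)C[C@H](O[Si](C(C)C)(C(C)C)C(C)C)C2=C1CO[Si](c1ccccc1)(c1ccccc1)C(C)(C)C
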